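The butenolide ring has C2 (lactone carbonyl) and C5 (the oxygen-bound ylidene carbon) on either side of the C3=C4 double bond, and both map onto carboxyl carbons. The only stereocentre, C1′, lies outside the ring on the C3 side chain. The ring is therefore traced back to a maleic anhydride and this to a terminal alkyne whose two sp carbons become C3 and C4. A single palladium-catalysed oxidative dicarbonylation joins alkyne, two CO and one oxygen atom, forming C2–C3, C4–C5 and both C–O1 bonds with cis geometry. Its substrate, (R)-hex-1-yn-3-yl acetate, already carries the C1′ configuration and the acetate of the target.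

Key step: step 4

Remark: the target is taken as drawn, with C1′ as R and the C5=CHBr bond as E, the vinylic bromine lying on the C4 side and anti to O1 (ring numbering O1, C2 carbonyl, C3 side chain, C4 bromine, C5 ylidene carbon).

Step 1
Reactants: 1 butanoyl chloride; 2 bis(trimethylsilyl)acetylene
Product: 3 1-(trimethylsilyl)hex-1-yn-3-one
Conditions: AlCl3 (1.1 equiv), CH2Cl2, 0 °C
Reagents that add atoms: none
Why: Friedel–Crafts-type acylation of an alkynylsilane, in which the acylium–AlCl3 complex attacks a silylated alkyne carbon (β-silyl stabilisation), chloride removes that silyl group, and the ynone formed is too deactivated to be acylated again.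

Step 2
Reactants: 3 1-(trimethylsilyl)hex-1-yn-3-one
Product: 4 (R)-1-(trimethylsilyl)hex-1-yn-3-ol
Conditions: RuCl[(R,R)-TsDPEN](p-cymene) (1 mol%, pre-activated with KOH, base washed out), i-PrOH, rt
Reagents that add atoms: none
Why: Noyori asymmetric transfer hydrogenation, in which the Ru–H/N–H catalyst passes hydride and proton through a six-membered transition state with the alkynyl group in the position next to the η6-arene, so the (R,R)-ligand should set the (R)-carbinol, and reduction of an ynone in 2-propanol is practically irreversible.

Step 3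
Reactants: 4 (R)-1-(trimethylsilyl)hex-1-yn-3-ol
Product: 6 (R)-hex-1-yn-3-yl acetate, via (R)-hex-1-yn-3-ol 5 (not isolated)
Conditions: Bu4NF (1.05 equiv), THF, 0 °C; then Ac2O (1.5 equiv), DMAP (cat.), 0 °C → rt
Reagents that add atoms: acetic anhydride, CC(=O)OC(C)=O
Why: Fluoride-induced protodesilylation of the alkynyl C–Si bond followed by DMAP-catalysed O-acetylation in the same flask, neither of which touches the C3–O bond, so the R configuration is kept and the volatile alcohol need not be isolated.

Step 4
Reactants: 6 (R)-hex-1-yn-3-yl acetate; 7 carbon monoxide (two molecules are taken up per molecule of 6)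
Product: 8 (R)-3-(1-acetoxybutyl)furan-2,5-dione
Conditions: PdI2 (1 mol%), KI (10 mol%), CO/air 4:1 (20 atm), dioxane/H2O (limited water), 60–80 °C
Reagents that add atoms: carbon monoxide, [C-]#[O+] (the second CO unit, which becomes the other ring carbonyl; the first is counted as reactant 7); water, O (its oxygen becomes ring O1 through the Pd–CO2H group); dioxygen from air, O=O (terminal oxidant; it regenerates the water consumed, so that O1 is drawn from it in the net equation)
Why: PdI2, CO and water give an I–Pd–CO2H species that adds syn across the C≡C bond of 6 (either regiochemistry of insertion leads to the same ring); a second CO then inserts into the vinyl–palladium bond and the neighbouring carboxyl oxygen attacks the acylpalladium carbon, releasing 8, HI and zerovalent palladium, which air and HI return to PdI2. The closest known reaction type is the PdI2/KI-catalysed oxidative dicarbonylation of terminal alkynes to maleic anhydrides in aqueous dioxane. The single ring is closed by 5-exo-trig O-acylation, equivalent to C–O reductive elimination from a six-membered acylpalladium carboxylate. No stereocentre is created: C1′ is a spectator whose bonds are not touched, and the cis relation of C2 and C5 follows from the syn insertion. The step needs double carbonylation to outrun capture of palladium intermediates by the side-chain oxygen and ionisation of the propargylic C–O bond; the acetate removes the free hydroxyl and is a poor leaving group, and the iodide-rich oxidising medium keeps zerovalent palladium short-lived.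

Step 5
Reactants: 8 (R)-3-(1-acetoxybutyl)furan-2,5-dione
Product: 10 (R)-1-(4-bromo-2,5-dioxo-2,5-dihydrofuran-3-yl)butyl acetate, via vicinal dibromide 9 (not isolated)
Conditions: Br2 (1.1 equiv), CH2Cl2, hν (visible), rt; excess Br2 removed; then i-Pr2NEt (1.05 equiv), −20 → 0 °C
Reagents that add atoms: bromine, BrBr
Why: Radical-chain addition of Br2 across the electron-poor C3=C4 bond followed by E1cB dehydrobromination, in which the only ring hydrogen, C4–H, is α to C5=O so that its enolate expels the C3 bromide and leaves bromine on C4, while the hindered amine at low temperature should spare the allylic acetate and C1′–H.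

Step 6
Reactants: 10 (R)-1-(4-bromo-2,5-dioxo-2,5-dihydrofuran-3-yl)butyl acetate; 11 carbon tetrabromide
Product: 12 (R)-1-[4-bromo-5-(dibromomethylene)-2-oxo-2,5-dihydrofuran-3-yl]butyl acetate
Conditions: CBr4 (2 equiv), PPh3 (4 equiv), CH2Cl2, 0 °C, premixed; then 10, 0 °C → rt
Reagents that add atoms: none
Why: Ramirez dibromomethylenation (a Wittig reaction of Ph3P=CBr2 with an anhydride carbonyl), expected at C5 because this carbonyl is flanked by the small, inductively activating C4 bromine whereas C2 is shielded by the branched C1′ substituent and is a less electrophilic vinylogous acyl bromide, and premixing leaves no free PPh3 to add at C4.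

Step 7
Reactants: 12 (R)-1-[4-bromo-5-(dibromomethylene)-2-oxo-2,5-dihydrofuran-3-yl]butyl acetate
Product: 13 acetoxyfimbrolide
Conditions: Pd(PPh3)4 (5 mol%), Bu3SnH (1.05 equiv, slow addition), toluene, 0 °C → rt, dark
Reagents that add atoms: none
Why: Palladium-catalysed hydrodebromination of a 1,1-dibromoalkene, in which zerovalent palladium should insert into the less hindered C–Br bond (syn to O1, remote from the C4 bromine) and hydride transfer from tin with reductive elimination proceeds with retention, leaving the bromine on the C4 side (5E), a geminal dibromoalkene being more reactive than the C4 monobromide.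

Compound list
1 | butanoyl chloride | CCCC(Cl)=O | starting material
2 | bis(trimethylsilyl)acetylene | C[Si](C)(C)C#C[Si](C)(C)C | starting material
3 | 1-(trimethylsilyl)hex-1-yn-3-one | CCCC(=O)C#C[Si](C)(C)C | intermediate
4 | (R)-1-(trimethylsilyl)hex-1-yn-3-ol | CCC[C@@H](O)C#C[Si](C)(C)C | intermediate
5 | (R)-hex-1-yn-3-ol | CCC[C@@H](O)C#C | intermediate (not isolated)
6 | (R)-hex-1-yn-3-yl acetate | CCC[C@@H](OC(C)=O)C#C | intermediate
7 | carbon monoxide | [C-]#[O+] | starting material
8 | (R)-3-(1-acetoxybutyl)furan-2,5-dione | CCC[C@@H](OC(C)=O)C1=CC(=O)OC1=O | intermediate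
9 | (1R)-1-(3,4-dibromo-2,5-dioxotetrahydrofuran-3-yl)butyl acetate, diastereomers at C3 and C4 | CCC[C@@H](OC(C)=O)C1(Br)C(Br)C(=O)OC1=O | intermediate (not isolated)
10 | (R)-1-(4-bromo-2,5-dioxo-2,5-dihydrofuran-3-yl)butyl acetate | CCC[C@@H](OC(C)=O)C1=C(Br)C(=O)OC1=O | intermediate
11 | carbon tetrabromide | BrC(Br)(Br)Br | starting material
12 | (R)-1-[4-bromo-5-(dibromomethylene)-2-oxo-2,5-dihydrofuran-3-yl]butyl acetate | CCC[C@@H](OC(C)=O)C1=C(Br)C(=C(Br)Br)OC1=O | intermediate
13 | acetoxyfimbrolide, (R)-1-[(5E)-4-bromo-5-(bromomethylene)-2-oxo-2,5-dihydrofuran-3-yl]butyl acetate | CCC[C@@H](OC(C)=O)C1=C(Br)/C(=C\Br)OC1=O | target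

Total step count: 7. Longest linear sequence: 7 steps (1 → 3 → 4 → 6 → 8 → 10 → 12 → 13).

Steps most likely to fail

Step 4. The propargylic acetate may ionise or migrate on palladium, or carbonylation may stop after one CO, so that the anhydride does not form. The fallback avoids alkyne carbonylation altogether and unmasks a 3-substituted furan as the maleic anhydride. It sets out from butanoyl chloride 1. Acyl Suzuki–Miyaura coupling with furan-3-ylboronic acid (Pd(PPh3)4, Cs2CO3, toluene) should give 1-(furan-3-yl)butan-1-one F1. Transfer hydrogenation with RuCl[(R,R)-TsDPEN](p-cymene) in HCO2H/Et3N should give (R)-1-(furan-3-yl)butan-1-ol F2, and Ac2O/DMAP its ester (R)-1-(furan-3-yl)butyl acetate F3. Sensitised photooxygenation (O2, tetraphenylporphyrin, hν, i-Pr2NEt, CH2Cl2, −78 °C) should convert the furan into the hydroxybutenolide (1R)-1-(2-hydroxy-5-oxo-2,5-dihydrofuran-3-yl)butyl acetate F4. Oxidation of the lactol with pyridinium chlorochromate, [C5H5NH][CrO3Cl], comes back to the route at 8.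

Step 6. Phosphorus nucleophiles may attack C4 in conjugate fashion, expelling bromide or the allylic acetate, faster than the ylide olefinates C5=O. The fallback brings in the exocyclic carbon without phosphorus and sets out from 10. Addition of LiCHBr2 (CH2Br2, LiN(i-Pr)2, THF, −95 °C) to the more electrophilic C5 carbonyl should give, after acidic work-up, the lactol (1R)-1-[4-bromo-5-(dibromomethyl)-5-hydroxy-2-oxo-2,5-dihydrofuran-3-yl]butyl acetate F5. Its dehydration (P2O5, CH2Cl2) comes back to the route at 12.

Step 7. Zerovalent palladium may also insert into the C4–Br bond or ionise the allylic acetate, or both exocyclic bromines may be reduced. The fallback makes the vinylic bromide by stereospecific bromodecarboxylation, which needs neither the tribromide nor palladium, and sets out from 10. Wittig reaction with Ph3P=CHCO2t-Bu (CHCl3, rt) followed by I2-catalysed equilibration should give tert-butyl (2Z)-2-[4-((1R)-1-acetoxybutyl)-3-bromo-5-oxofuran-2(5H)-ylidene]acetate F6, with the ester syn to O1 and away from the C4 bromine. CF3CO2H should free (2Z)-2-[4-((1R)-1-acetoxybutyl)-3-bromo-5-oxofuran-2(5H)-ylidene]acetic acid F7. Anti addition of Br2 (CH2Cl2, 0 °C) should give 2-bromo-2-[4-((1R)-1-acetoxybutyl)-2,3-dibromo-5-oxo-2,5-dihydrofuran-2-yl]acetic acid F8, which is not isolated. NaHCO3 in DMF then triggers anti decarboxylative loss of the C5 bromide, which places the remaining bromine on the C4 side and comes back to the route at 13.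

Further compounds
F1 | step 4 | 1-(furan-3-yl)butan-1-one | CCCC(=O)c1ccoc1
F2 | step 4 | (R)-1-(furan-3-yl)butan-1-ol | CCC[C@@H](O)c1ccoc1
F3 | step 4 | (R)-1-(furan-3-yl)butyl acetate | CCC[C@@H](OC(C)=O)c1ccoc1
F4 | step 4 | (1R)-1-(2-hydroxy-5-oxo-2,5-dihydrofuran-3-yl)butyl acetate, both lactol epimers | CCC[C@@H](OC(C)=O)C1=CC(=O)OC1O
F5 | step 6 | (1R)-1-[4-bromo-5-(dibromomethyl)-5-hydroxy-2-oxo-2,5-dihydrofuran-3-yl]butyl acetate, both C5 epimers | CCC[C@@H](OC(C)=O)C1=C(Br)C(O)(C(Br)Br)OC1=O
F6 | step 7 | tert-butyl (2Z)-2-[4-((1R)-1-acetoxybutyl)-3-bromo-5-oxofuran-2(5H)-ylidene]acetate | CCC[C@@H](OC(C)=O)C1=C(Br)/C(=C/C(=O)OC(C)(C)C)OC1=O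
F7 | step 7 | (2Z)-2-[4-((1R)-1-acetoxybutyl)-3-bromo-5-oxofuran-2(5H)-ylidene]acetic acid | CCC[C@@H](OC(C)=O)C1=C(Br)/C(=C/C(=O)O)OC1=O
F8 | step 7 | 2-bromo-2-[4-((1R)-1-acetoxybutyl)-2,3-dibromo-5-oxo-2,5-dihydrofuran-2-yl]acetic acid, anti adduct from both faces | CCC[C@@H](OC(C)=O)C1=C(Br)C(Br)(C(Br)C(=O)O)OC1=O
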